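**Plan**
- Retrosynthesis first removes the acetate, the C7–O bond (allylic oxidation) and C8=C17 (methylenation), leaving methyl 8-oxo-17-norlabdan-15-oate.
- Ring A is then cut at C3–C4. This is possible because ring A carries no functional group: C3 is a plain CH2 and C4 a quaternary carbon with two methyls next to the ring-fusion carbon C5. C4 can therefore arise as the tertiary radical of an isopropenyl group on C5, and C3 as the carbon of an aldehyde sulfonylhydrazone whose nitrogen is lost afterwards.
- The remaining ring B ketone maps onto (1R,5R)-verbenone, all ten carbons of which are kept (C4–C10, C18–C20). Its cyclobutane bond C4–C7 is cut by acid, C10–C1 comes from a vinyl conjugate addition, C2–C3 from hydroformylation, and C9–C11 from an enolate alkylation.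
- Forward order: side-chain iodide; vinyl addition and alkylation on the bicyclic ketone; cyclobutane cleavage (ring B alone); aldehyde and hydrazone; radical closure of ring A; methylenation, allylic hydroxylation, acetylation.
- Stereochemistry: C5 is the verbenone bridgehead; C10 comes from addition anti to the CMe2 bridge, which fixes the trans ring fusion; C9 is set by base equilibration (equatorial chain); C7 by the ene/[2,3] course of SeO2 on the α-face; C13 from (S)-methyl hydrogen 3-methylglutarate.

Key step: step 7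

Remark: labdane locants (C1–C20) are used for positions throughout; (1R,5R)-(+)-verbenone and (S)-methyl hydrogen 3-methylglutarate are taken as purchasable.

**Step 1**
Reactants: 1 (3S)-5-methoxy-3-methyl-5-oxopentanoic acid
Product: 2 methyl (3S)-5-hydroxy-3-methylpentanoate
Conditions: BH3·SMe2 (1.1 equiv), THF, −15 °C → rt; MeOH quench
Reagents that add atoms: none
Why: Chemoselective borane reduction of a carboxylic acid (via the acyloxyborane) is much faster than reduction of the methyl ester, and the stereocentre is not involved.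

**Step 2**
Reactants: 2 methyl (3S)-5-hydroxy-3-methylpentanoate
Product: 3 methyl (3R)-5-iodo-3-methylpentanoate
Conditions: I2, PPh3, imidazole, CH2Cl2, 0 °C → rt
Reagents that add atoms: iodine, II
Why: Appel-type iodination is an SN2 displacement at the primary carbon and leaves the stereocentre untouched (the descriptor changes to R only because iodine changes the CIP priorities).

**Step 3**
Reactants: 4 (1R,5R)-4,6,6-trimethylbicyclo[3.1.1]hept-3-en-2-one [(+)-verbenone]
Product: 5 (1R,4S,5S)-4-ethenyl-4,6,6-trimethylbicyclo[3.1.1]heptan-2-one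
Conditions: CH2=CHMgBr (1.5 equiv), CuBr·SMe2 (10 mol %), THF, −40 → 0 °C; aq NH4Cl
Reagents that add atoms: vinylmagnesium bromide, C=C[Mg]Br
Why: Copper-catalysed conjugate addition to the β,β-disubstituted enone builds the quaternary carbon (later C10); the vinyl group should enter the face opposite the gem-dimethyl bridge, so the methyl ends syn and the vinyl anti to that bridge.

**Step 4**
Reactants: 5 (1R,4S,5S)-4-ethenyl-4,6,6-trimethylbicyclo[3.1.1]heptan-2-one; 3 methyl (3R)-5-iodo-3-methylpentanoate
Product: 6 methyl (3S)-5-[(1R,3S,4S,5S)-4-ethenyl-4,6,6-trimethyl-2-oxobicyclo[3.1.1]heptan-3-yl]-3-methylpentanoate (side chain anti to the gem-dimethyl bridge)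
Conditions: LiN(iPr)2, THF, −78 °C; then 3, DMPU, −78 → 0 °C
Reagents that add atoms: none
Why: Enolate alkylation: only one enolate can form (the other α-carbon is a bridgehead) and it should be alkylated by the primary iodide anti to the bridge; the configuration of this centre (later C9) does not matter because step 5 equilibrates it.

**Step 5**
Reactants: 6 methyl (3S)-5-[(1R,3S,4S,5S)-4-ethenyl-4,6,6-trimethyl-2-oxobicyclo[3.1.1]heptan-3-yl]-3-methylpentanoate
Product: 8 methyl (3S)-5-[(1R,2S,3S)-2-ethenyl-2-methyl-6-oxo-3-(prop-1-en-2-yl)cyclohexyl]-3-methylpentanoate, via enol acetate 7 (not isolated)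
Conditions: BF3·OEt2 (cat.), Zn(OAc)2 (cat.), Ac2O, 0 °C → rt; then NaOMe (cat.), MeOH, rt → 40 °C
Reagents that add atoms: acetic anhydride, CC(=O)OC(C)=O (supplies the acetyl group of 7 only; 8 keeps none of it)
Why: Lewis acid-promoted acetolytic cyclobutane cleavage of a nopinone-type ketone: the ring bond α to the activated carbonyl ionises to an enol acetate and a tertiary cation that loses a methyl proton (E1) to give the isopropenyl group, and methanolysis then frees the ketone while NaOMe equilibrates C9 to the isomer with all three ring substituents equatorial; the verbenone bridgehead survives as C5.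

**Step 6**
Reactants: 8 methyl (3S)-5-[(1R,2S,3S)-2-ethenyl-2-methyl-6-oxo-3-(prop-1-en-2-yl)cyclohexyl]-3-methylpentanoate
Product: 10 methyl (3S)-3-methyl-5-[(1R,2S,3S)-2-methyl-2-{(3E)-3-[2-(4-methylbenzenesulfonyl)hydrazinylidene]propyl}-6-oxo-3-(prop-1-en-2-yl)cyclohexyl]pentanoate, via aldehyde 9 (not isolated)
Conditions: Rh(acac)(CO)2 (1 mol %), PPh3 (10 mol %), CO/H2 (1:1, 10 bar), toluene, 50 °C; then TsNHNH2 (1.05 equiv), MeOH, rt
Reagents that add atoms: carbon monoxide, [C-]#[O+]; 4-methylbenzenesulfonohydrazide, Cc1ccc(cc1)S(=O)(=O)NN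
Why: Rh-catalysed hydroformylation should take the monosubstituted vinyl group (linear aldehyde only, since the branched position is neopentylic and the alkene cannot isomerise) in preference to the slower 1,1-disubstituted isopropenyl group, and hydrazone condensation then occurs at the unhindered aldehyde and not at the α-branched ketone.

**Step 7**
Reactants: 10 methyl (3S)-3-methyl-5-[(1R,2S,3S)-2-methyl-2-{(3E)-3-[2-(4-methylbenzenesulfonyl)hydrazinylidene]propyl}-6-oxo-3-(prop-1-en-2-yl)cyclohexyl]pentanoate
Product: 12 methyl (13S)-8-oxo-17-norlabdan-15-oate, via cyclic hydrazide 11 (not isolated)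
Conditions: Fe(acac)3 (30 mol %), PhSiH3 (2.5 equiv), MeOH/THF, 60 °C; then NaOAc, MeOH, 65 °C
Reagents that add atoms: none
Why: An iron hydride formed from Fe(acac)3 and PhSiH3 transfers a hydrogen atom to the CH2 end of the isopropenyl group (metal-hydride hydrogen-atom transfer), the tertiary radical at C4 adds to the hydrazone carbon C3, the hydrazinyl radical is reduced and protonated to hydrazide 11, and base then expels sulfinate to give a monoalkyl diazene that loses N2 and leaves C3 as CH2. The closest known reactions are the iron-mediated reductive coupling of olefins with sulfonyl hydrazones (olefin hydromethylation and its intramolecular alkene–hydrazone form) and the diazene decomposition that ends the reduction of tosylhydrazones to methylene groups (Wolff–Kishner type). Ring A closes in the 6-exo-trig mode through a chair transition state. No lasting stereocentre is formed (C3 of 11 is erased), and the trans ring fusion follows from the trans, diequatorial placement that the isopropenyl group on C5 and the three-carbon arm on C10 already have in 10. The step needs hydrogen-atom transfer to the electron-rich 1,1-disubstituted alkene and cyclisation faster than quenching of the radical: the isopropenyl group is the only alkene left, the C=N acceptor is held six atoms away on the chair, and addition to the ketone would give a strained bicyclo[2.2.1] alkoxyl radical that reverts.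

**Step 8**
Reactants: 12 methyl (13S)-8-oxo-17-norlabdan-15-oate
Product: 13 methyl (13S)-labd-8(17)-en-15-oate
Conditions: Ph3PCH3Br, KN(SiMe3)2, toluene, 0 → 90 °C
Reagents that add atoms: methyltriphenylphosphonium bromide, C[P+](c1ccccc1)(c1ccccc1)c1ccccc1.[Br-]
Why: Wittig methylenation of the hindered ketone with the salt-free ylide should leave the ester alone, and any enolisation returns C9 to its stable configuration with the side chain equatorial.

**Step 9**
Reactants: 13 methyl (13S)-labd-8(17)-en-15-oate
Product: 14 methyl (13S)-7α-hydroxylabd-8(17)-en-15-oate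
Conditions: SeO2 (0.3 equiv), t-BuOOH (2 equiv), CH2Cl2, 0 °C → rt
Reagents that add atoms: tert-butyl hydroperoxide, CC(C)(C)OO (oxygen source; SeO2, O=[Se]=O, is the catalytic carrier)
Why: SeO2 allylic hydroxylation (ene reaction, then [2,3]-sigmatropic shift) should remove the axial 7α-hydrogen of the CH2 group in preference to the tertiary C9–H and deliver oxygen to the same α-face, giving the axial 7α-alcohol.

**Step 10**
Reactants: 14 methyl (13S)-7α-hydroxylabd-8(17)-en-15-oate
Product: 15 methyl (13S)-7α-acetoxylabd-8(17)-en-15-oate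
Conditions: Ac2O, pyridine, 4-(dimethylamino)pyridine (cat.), CH2Cl2, rt
Reagents that add atoms: acetic anhydride, CC(=O)OC(C)=O
Why: Nucleophile-catalysed acetylation of the secondary allylic alcohol proceeds with retention at C7.

**Compound list**
1 | (3S)-5-methoxy-3-methyl-5-oxopentanoic acid | OC(=O)C[C@H](C)CC(=O)OC | starting material
2 | methyl (3S)-5-hydroxy-3-methylpentanoate | OCC[C@H](C)CC(=O)OC | intermediate
3 | methyl (3R)-5-iodo-3-methylpentanoate | ICC[C@H](C)CC(=O)OC | intermediate
4 | (1R,5R)-4,6,6-trimethylbicyclo[3.1.1]hept-3-en-2-one, (+)-verbenone | CC1=CC(=O)[C@@H]2C[C@H]1C2(C)C | starting material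
5 | (1R,4S,5S)-4-ethenyl-4,6,6-trimethylbicyclo[3.1.1]heptan-2-one (vinyl anti to the CMe2 bridge) | C=C[C@]1(C)CC(=O)[C@@H]2C[C@H]1C2(C)C | intermediate
6 | methyl (3S)-5-[(1R,3S,4S,5S)-4-ethenyl-4,6,6-trimethyl-2-oxobicyclo[3.1.1]heptan-3-yl]-3-methylpentanoate (side chain and vinyl both anti to the CMe2 bridge) | C=C[C@]1(C)[C@H](CC[C@H](C)CC(=O)OC)C(=O)[C@@H]2C[C@H]1C2(C)C | intermediate
7 | methyl (3S)-5-[(1S,5S,6S)-2-acetoxy-6-ethenyl-6-methyl-5-(prop-1-en-2-yl)cyclohex-2-en-1-yl]-3-methylpentanoate (C7=C8 enol acetate, 9-epi series) | CC(=O)OC1=CC[C@@H](C(C)=C)[C@](C)(C=C)[C@@H]1CC[C@H](C)CC(=O)OC | intermediate (not isolated)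
8 | methyl (3S)-5-[(1R,2S,3S)-2-ethenyl-2-methyl-6-oxo-3-(prop-1-en-2-yl)cyclohexyl]-3-methylpentanoate (isopropenyl and side chain cis to the ring methyl, trans to vinyl) | O=C1CC[C@@H](C(C)=C)[C@](C)(C=C)[C@H]1CC[C@H](C)CC(=O)OC | intermediate
9 | methyl (3S)-3-methyl-5-[(1R,2S,3S)-2-methyl-6-oxo-2-(3-oxopropyl)-3-(prop-1-en-2-yl)cyclohexyl]pentanoate | O=C1CC[C@@H](C(C)=C)[C@](C)(CCC=O)[C@H]1CC[C@H](C)CC(=O)OC | intermediate (not isolated)
10 | methyl (3S)-3-methyl-5-[(1R,2S,3S)-2-methyl-2-{(3E)-3-[2-(4-methylbenzenesulfonyl)hydrazinylidene]propyl}-6-oxo-3-(prop-1-en-2-yl)cyclohexyl]pentanoate | O=C1CC[C@@H](C(C)=C)[C@](C)(CC/C=N/NS(=O)(=O)c2ccc(C)cc2)[C@H]1CC[C@H](C)CC(=O)OC | intermediate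
11 | methyl (13S)-3β-[2-(4-methylbenzenesulfonyl)hydrazinyl]-8-oxo-17-norlabdan-15-oate | O=C1CC[C@H]2C(C)(C)[C@@H](NNS(=O)(=O)c3ccc(C)cc3)CC[C@]2(C)[C@H]1CC[C@H](C)CC(=O)OC | intermediate (not isolated)
12 | methyl (13S)-8-oxo-17-norlabdan-15-oate (5α-H, 9α-H, 10β-methyl) | O=C1CC[C@H]2C(C)(C)CCC[C@]2(C)[C@H]1CC[C@H](C)CC(=O)OC | intermediate
13 | methyl (5S,9S,10S,13S)-labd-8(17)-en-15-oate | C=C1CC[C@H]2C(C)(C)CCC[C@]2(C)[C@H]1CC[C@H](C)CC(=O)OC | intermediate
14 | methyl (13S)-7α-hydroxylabd-8(17)-en-15-oate | C=C1[C@H](O)C[C@H]2C(C)(C)CCC[C@]2(C)[C@H]1CC[C@H](C)CC(=O)OC | intermediate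
15 | methyl (5S,7R,9R,10S,13S)-7-acetoxylabd-8(17)-en-15-oate (7α-acetate) | C=C1[C@H](OC(C)=O)C[C@H]2C(C)(C)CCC[C@]2(C)[C@H]1CC[C@H](C)CC(=O)OC | target

**Totals**
Total step count: 10 (steps 5, 6 and 7 each run as two operations without isolating the intermediate).
Longest linear sequence: 9 steps (1 → 2 → 3 → 6 → 8 → 10 → 12 → 13 → 14 → 15).

**Steps most likely to fail**

Step 7. The tertiary radical may be quenched by a second hydrogen-atom transfer (isopropenyl reduced to isopropyl) before it reaches the hydrazone, or the hydrazide may not lose nitrogen cleanly. The fallback sets out from aldehyde 9 (step 6 stopped before the hydrazide is added) and returns at 12. The aldehyde alone is methylenated (Ph3P=CH2, 1 equiv, THF, −78 °C) to methyl (3S)-5-[(1R,2S,3S)-2-(but-3-en-1-yl)-2-methyl-6-oxo-3-(prop-1-en-2-yl)cyclohexyl]-3-methylpentanoate F1. Ring-closing metathesis with the second-generation Grubbs catalyst (CH2Cl2, 40 °C) then closes ring A as the trisubstituted alkene methyl (13S)-8-oxo-17,19-dinorlabd-3-en-15-oate F2. The missing methyl group is added at C4 by iron-mediated olefin hydromethylation (Fe(acac)3, PhSiH3, formaldehyde 4-methylbenzenesulfonylhydrazone, THF/MeOH, rt; then MeOH, 65 °C). This passes through methyl (13S)-18-[2-(4-methylbenzenesulfonyl)hydrazinyl]-8-oxo-17-norlabdan-15-oate F3, which loses sulfinate and nitrogen to give 12.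

Step 4. C-alkylation at the hindered enolate carbon next to the quaternary centre may be slow, so that proton transfer to the ester or attack of the enolate on the ester carbonyl takes over. The fallback sets out from 5 and 2 and returns at 6. Alcohol 2 is oxidised with Dess–Martin periodinane to methyl (3S)-3-methyl-5-oxopentanoate F4. The lithium enolate of 5 adds to F4 (aldol addition, THF, −78 °C) to give the β-hydroxy ketone, methyl (3S)-5-hydroxy-3-methyl-5-[4-ethenyl-4,6,6-trimethyl-2-oxobicyclo[3.1.1]heptan-3-yl]pentanoate F5, as a mixture of carbinol epimers. Mesylation (MeSO2Cl, Et3N) gives the mesylate of that aldol F6, and elimination with DBU gives the (Z)-alkylidene ketone F7. Conjugate reduction with [(Ph3P)CuH]6 (toluene, rt) should give 6 together with its C9 epimer F8, and both converge on 8 under the NaOMe equilibration of step 5.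

Step 5. The tertiary cation may be captured by acetate, or may lose the ring proton at C5 (isopropylidene isomer, with loss of the C5 stereocentre) in place of a methyl proton. The fallback sets out from 6 and returns at 8. Ring opening with Me3SiI (made from Me3SiCl and NaI, MeCN, 0 °C), in which iodide traps the cation, gives the silyl enol ether of the ring-opened tertiary iodide F9. Aqueous work-up hydrolyses it to the tertiary iodide, methyl (3S)-5-[2-ethenyl-3-(2-iodopropan-2-yl)-2-methyl-6-oxocyclohexyl]-3-methylpentanoate F10. E2 elimination with DBU (toluene, 80 °C) should take the accessible methyl proton, equilibrate C9 and give 8.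

**Further compounds**
F1 | step 7 | methyl (3S)-5-[(1R,2S,3S)-2-(but-3-en-1-yl)-2-methyl-6-oxo-3-(prop-1-en-2-yl)cyclohexyl]-3-methylpentanoate | O=C1CC[C@@H](C(C)=C)[C@](C)(CCC=C)[C@H]1CC[C@H](C)CC(=O)OC
F2 | step 7 | methyl (13S)-8-oxo-17,19-dinorlabd-3-en-15-oate | O=C1CC[C@H]2C(C)=CCC[C@]2(C)[C@H]1CC[C@H](C)CC(=O)OC
F3 | step 7 | methyl (13S)-18-[2-(4-methylbenzenesulfonyl)hydrazinyl]-8-oxo-17-norlabdan-15-oate | O=C1CC[C@H]2[C@](C)(CNNS(=O)(=O)c3ccc(C)cc3)CCC[C@]2(C)[C@H]1CC[C@H](C)CC(=O)OC
F4 | step 4 | methyl (3S)-3-methyl-5-oxopentanoate | O=CC[C@H](C)CC(=O)OC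
F5 | step 4 | aldol of 5 and F4, methyl (3S)-5-hydroxy-3-methyl-5-[4-ethenyl-4,6,6-trimethyl-2-oxobicyclo[3.1.1]heptan-3-yl]pentanoate (attached anti to the CMe2 bridge; carbinol epimers) | C=C[C@]1(C)[C@H](C(O)C[C@H](C)CC(=O)OC)C(=O)[C@@H]2C[C@H]1C2(C)C
F6 | step 4 | mesylate of aldol F5 (carbinol epimers) | C=C[C@]1(C)[C@H](C(OS(C)(=O)=O)C[C@H](C)CC(=O)OC)C(=O)[C@@H]2C[C@H]1C2(C)C
F7 | step 4 | (Z)-alkylidene ketone, methyl (3S)-5-[4-ethenyl-4,6,6-trimethyl-2-oxobicyclo[3.1.1]heptan-3-ylidene]-3-methylpentanoate | C=C[C@]1(C)/C(=C/C[C@H](C)CC(=O)OC)C(=O)[C@@H]2C[C@H]1C2(C)C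
F8 | step 4 | C9 epimer of 6 (side chain syn to the CMe2 bridge) | C=C[C@]1(C)[C@@H](CC[C@H](C)CC(=O)OC)C(=O)[C@@H]2C[C@H]1C2(C)C
F9 | step 5 | trimethylsilyl enol ether of the ring-opened tertiary iodide | C[Si](C)(C)OC1=CC[C@@H](C(C)(C)I)[C@](C)(C=C)[C@@H]1CC[C@H](C)CC(=O)OC
F10 | step 5 | methyl (3S)-5-[2-ethenyl-3-(2-iodopropan-2-yl)-2-methyl-6-oxocyclohexyl]-3-methylpentanoate (9-epi series) | O=C1CC[C@@H](C(C)(C)I)[C@](C)(C=C)[C@@H]1CC[C@H](C)CC(=O)OC
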